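Atom numbers follow the atom order of the target SMILES (C1 is the methyl on C2, O4 the oxygen on C3, C7 the carbinol carbon of the side chain, O34 the ring C oxygen on C18). Rings: A (C2, C3, C5, C6, C11, C18), B (C11, C12, C13, C14, O16, C17), C (C18, C19, C20, C31, O34), D (C20, C22, C24, C33, O32, C31), E (C24, C25, O27, C28, C33), F (C28, O30, C31, O32, C33).

Assumption: the enantiomers named for the phosphoramidite (step 9), the silylated alkaloid (step 16) and the oxazolidinone of the fallbacks are those expected from the accepted models to give the configurations drawn; each is available in both (pseudo)enantiomeric forms, and the antipode is used if the sense of induction proves opposite.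

## Analysis of the target

Chermebilaene B is hexacyclic. Cyclohexane ring A carries a spiro δ-lactone at C11 (ring B) and, at C18, a spiro five-membered ring C whose carbon C31 is an orthoester shared with rings D and F. Ring E is a γ-lactone whose alkoxy carbon C28 is at the same time a ketal carbon of ring F. There are eleven stereocentres (C2, C3, C6, C11, C18, C20, C22, C24, C28, C31, C33); C28 and C31 are fixed once the cage is closed. On ring A the C1 methyl, O4, the C7 side chain, C17 and O34 all lie on one face, with C12 and C19 on the other. The C1 methyl therefore sits cis to both flanking oxygens, which is the less stable orientation and has to be set kinetically. C11 and C18 are adjacent fully substituted carbons, and C20 is a third quaternary centre next to the tertiary C22. The sensitive groups are the orthoester, the acylated ketal at C28 (a masked γ-keto acid), the C33 oxygen β to the C25 carbonyl (elimination) and the tertiary C7 carbinol. The strategy rests on the C24–C33 bond: it joins the α-carbon of the C25 carboxyl to the carbinol carbon next to the latent methyl ketone C28, an aldol-type relationship. In the target, however, C25 is bound to the C28 oxygen (O27) and not to the aldol oxygen O32, which is needed for the orthoester. A β-lactone made by ketene–aldehyde cycloaddition forms C24–C33 and parks C25 on O32 in a strained ring, which later passes the acyl group to the C28 hydrate and frees O32.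

## Retrosynthetic reasoning

27 to 26: only the two O–Si bonds are cut. The C3 and C7 hydroxyls must be masked through enolate, acid chloride and ketene chemistry, and silyl ethers can be removed at the end by fluoride without aqueous acid, which the orthoester would not tolerate.

26 to 25: C31–O32 and C31–O30 are cut, opening rings D and F. The orthoester is the most labile function and is therefore made last. The cut returns ring C as an ordinary γ-lactone and a cis-diol on ring E, carried as its acetonide. The forward step must add both oxygens to the C31 carbonyl with loss of the acetonide ketone, and this is geometrically possible only if C22 and O32 are cis on ring E.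

25 to 24: no bond is cut; C24 is inverted. The cycloaddition delivers the cis β-lactone, which after acyl transfer places C22 trans to O32 on ring E. The forward step is a kinetic protonation of the ring E enolate on the convex face of the bicyclic acetonide, which gives the contra-thermodynamic epimer that the cage needs.

24 to 21: C25–O27 is cut and C25–O32 reconnected, so that ring E becomes a β-lactone and the C28 ketal a dioxolane. The gain is that 21 is the direct product of a (2+2) cycloaddition, and its ring strain drives the acyl transfer to the C28 hydrate in the forward direction.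

21 to 16 and 19: C24–C33 and C25–O32 are cut together. This is the most convergent cut in the cage region: it splits off a three-carbon aldehyde without α-hydrogens and leaves an acid chloride that holds all of rings A, B and C. The forward step must form the two bonds, set C33 by catalyst control and tolerate two lactones and two silyl ethers.

16 back to 12: functional-group changes only. The acid chloride comes from acid 15. The ring B lactone (C14–O16) and the C25 acid arise together by one oxidation of triol 14, which comes from diol 13 by loss of the benzyl group, and 13 from the two terminal alkenes of 12. Ring B is kept latent until here on purpose: its C13 hydrogens would compete with C20–H in the enolate step that precedes.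

12 to 9 and 10: C20–C22 is cut. A branched-selective allylic substitution makes the quaternary C20 and the tertiary C22 in one step, with C22 under catalyst control and C20 under control of the spiro lactone face. The vinyl group it leaves is the latent C24–C25 acid.

9 to 8: C18–C19 and O34–C31 are cut. A reductive ketyl–olefin coupling with lactonisation builds ring C in one step on the C18 ketone and uses the crowding of the lower face of ring A to set C18.

8 back to 5: no skeletal bond is cut. The cis relationship of the C1 methyl and O4, both anti to the C2 hydrogen, corresponds to an anti addition of H and O across C2=C3, which hydroboration cannot give. It is obtained from the syn epoxy alcohol 7 by a stereospecific 1,2-hydride shift from C18 to C2, which at the same time regenerates the C18 ketone. Epoxy alcohol 7 comes from allylic alcohol 6 and this from enone 5.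

5 back to 1: C11–C12 and then C11–C17 are cut. Two successive enolate alkylations of the only α′ position make C11; the order (C17 first, C12 second) sets its configuration because the second electrophile enters anti to the C6 side chain. Hydration of the isopropenyl group gives C7–O10. Compound 1 supplies C6, the C1 methyl and the enone.

19 back to 17: the aldehyde is the reduced, ketal-protected form of pyruvate ester 17.

## Alternatives that were turned down

Alternative 1: The decalin bonds C6–C7 and C11–C18 are disconnected to an acyclic epoxy triene, and the extra carbocycle (C7, C14, C13, C12) is later cut between C7 and C14 to reveal ring B and the C7 carbinol. In the forward key step Cp2TiCl (trivalent titanium), made from Cp2TiCl2 (tetravalent titanium) and manganese, opens the C14–C7 epoxide at the tertiary carbon; the C7 radical adds to C6, the C11 radical to C18, and the cascade ends as the exocyclic C1=C2 alkene in the trans-decalin hydroxy acetate A1. It forms two rings and two C–C bonds in one step from a flat precursor, sets C6 and C11 trans, and keeps the C14 oxygen for the later ring excision; on ring-forming economy it is stronger than the stepwise alkylations 3 to 5 of the chosen route. Against it for this target: C18 arrives as a methine carrying C19, not as the tertiary C–O centre needed, so a late oxidation at a hindered tertiary carbon would be required. C3 has no oxygen. The absolute configuration rests on an enantioselective epoxidation whose own stereocentre (C14) is later destroyed. The excision of the extra ring costs at least three further steps, and nothing of rings C to F is addressed. The chosen route takes C6 from the chiral pool, keeps C18 as a ketone that is used twice (hydride shift, ring C) and spends its key step on the cage.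

Alternative 2: C14–O16 and C7–O10 are traced back to a C7–C14 bond of a decalin enedione. A peracid inserts oxygen between the C14 carbonyl and the quaternary C7 (the better migrating group), and the C17 hydroxyl then takes the acyl group from O10, which closes ring B and liberates the tertiary carbinol in the spiro-lactone enone A2. This creates ring B and the C7 carbinol in one operation with predictable regiochemistry, the decalin can come from a catalytic asymmetric annulation, and A2 carries the same enone as compound 5; for reaching rings A and B it is about as short as the chosen sequence and more elegant. Against it: it needs an angular hydroxymethyl decalin, which is less accessible than the methyl congeners. The trans relationship at C6/C11 must be set separately, and the peracid must distinguish two ketones. Above all, ring B is unmasked early, so its C13 hydrogens compete with C20–H in the enolate chemistry that builds C20 and C22. The chosen route avoids this by carrying ring B as an allyl group and a benzyl ether until acid 15.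

Alternative 3: C18–C19 is disconnected. Rh2(O2CCPh3)4 (divalent rhodium) turns a diazo ester at C19, tethered through the C20–C31 ester on O34, into a carbenoid that inserts into the axial C18–H bond (activated by O34) with retention and closes ring C as the spiro γ-lactone diester A3. The strategy is convergent: the C20–C25 chain with C20 and C22 can be built in an acyclic setting and attached by esterification. On control of C20 and C22 it is stronger than step 9 of the chosen route, which relies on the facial bias of the spiro lactone. Against it: the hindered C18 carbinol (next to quaternary C11) must be acylated by an acid with a quaternary α-carbon. The extra ester on C19 must afterwards be removed in the presence of four other carboxyl derivatives. Insertion into C2–H or C22–H competes, and C18 must be a carbinol methine, which excludes the ketone-based control of C2 used here. The chosen route closes ring C in one step from ketone 8 without an extra carboxyl and keeps the main risk in the cage-forming step.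

Key step: step 16

## Route

Step 1
Reactants: 1 (R)-carvone
Product: 2 (5R)-5-(2-hydroxypropan-2-yl)-2-methylcyclohex-2-en-1-one
Conditions: 50% aq. H2SO4, 0 °C
Reagents that add atoms: water, O
Why: Acid-catalysed Markovnikov hydration of the 1,1-disubstituted alkene through the tertiary cation; the conjugated alkene is deactivated toward protonation and the stereocentre (C6 of the target) is not touched.

Step 2
Reactants: 2 (5R)-5-(2-hydroxypropan-2-yl)-2-methylcyclohex-2-en-1-one
Product: 3 (5R)-2-methyl-5-[2-(triethylsilyloxy)propan-2-yl]cyclohex-2-en-1-one
Conditions: Et3SiOTf, 2,6-lutidine, CH2Cl2, −78 → 0 °C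
Reagents that add atoms: triethylsilyl triflate, CC[Si](CC)(CC)OS(=O)(=O)C(F)(F)F
Why: Silylation of a tertiary alcohol with a silyl triflate; the ether (O10) masks the carbinol for the enolate, organometallic and acid chloride steps.

Step 3
Reactants: 3 (5R)-2-methyl-5-[2-(triethylsilyloxy)propan-2-yl]cyclohex-2-en-1-one
Product: 4 6-(benzyloxymethyl) enone (CH2OBn trans to the side chain)
Conditions: LiN(iPr)2, THF, −78 °C; BnOCH2Cl, −78 → −40 °C
Reagents that add atoms: benzyl chloromethyl ether, ClCOCc1ccccc1
Why: Kinetic cross-conjugated enolate formation at the only α′ position and C-alkylation by a reactive alkoxymethyl chloride introduces C17; the configuration at C11 is of no consequence because the centre is enolised again in step 4.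

Step 4
Reactants: 4 6-(benzyloxymethyl) enone (CH2OBn trans to the side chain)
Product: 5 6-allyl-6-(benzyloxymethyl) enone (allyl trans and CH2OBn cis to the side chain)
Conditions: LiN(iPr)2, THF/DMPU, −78 °C; allyl bromide, −78 → −40 °C
Reagents that add atoms: allyl bromide, C=CCBr
Why: Second enolate alkylation; the electrophile should approach anti to the bulky C6 side chain, so that C12 ends trans and C17 cis to C7, which is the C11 configuration of the target. The low temperature guards against loss of benzyloxide from the β-alkoxy enolate.

Step 5
Reactants: 5 6-allyl-6-(benzyloxymethyl) enone (allyl trans and CH2OBn cis to the side chain)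
Product: 6 allylic alcohol (C18 hydroxyl cis to the C7 side chain and to C17)
Conditions: NaBH4, CeCl3·7H2O, MeOH, −40 → 0 °C
Reagents that add atoms: none
Why: Luche 1,2-reduction; the lower face of the carbonyl is screened by C17 and the C7 side chain, so hydride should add from the face of the allyl group and place the C18 hydroxyl cis to C17 and C7.

Step 6
Reactants: 6 allylic alcohol (C18 hydroxyl cis to the C7 side chain and to C17)
Product: 7 syn 2,3-epoxy alcohol (epoxide oxygen on the face of the C18 hydroxyl)
Conditions: VO(acac)2 (cat.), tBuOOH, CH2Cl2, 0 °C → rt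
Reagents that add atoms: tert-butyl hydroperoxide, CC(C)(C)OO
Why: Hydroxyl-directed epoxidation: the vanadium alkoxide delivers the peroxide oxygen to the allylic trisubstituted alkene on the face of the hydroxyl, which sets the C3–O bond on the face of O34; the remote allyl group is not activated.

Step 7
Reactants: 7 syn 2,3-epoxy alcohol (epoxide oxygen on the face of the C18 hydroxyl)
Product: 8 β-silyloxy ketone (C18 ketone; C1 methyl and C3 OTBS cis)
Conditions: tBuMe2SiOTf, iPr2NEt, 4 Å MS, CH2Cl2, −40 °C
Reagents that add atoms: tert-butyldimethylsilyl triflate, CC(C)(C)[Si](C)(C)OS(=O)(=O)C(F)(F)F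
Why: Non-aldol aldol rearrangement of an epoxy silyl ether: the triflate silylates the carbinol and activates the epoxide, the C2–O bond ionises at the tertiary carbon, and the C18 hydrogen, which lies on the face opposite the departing oxygen, shifts to C2 with inversion. The C1 methyl therefore ends cis to the C3 oxygen, the epoxide oxygen stays on C3 as its TBS ether, and the oxocarbenium at C18 loses silyl to give the ketone. The weak amine base at low temperature should leave the kinetically set C2 centre untouched.

Step 8
Reactants: 8 β-silyloxy ketone (C18 ketone; C1 methyl and C3 OTBS cis)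
Product: 9 spiro α-methyl γ-lactone (ring C; both C20 epimers)
Conditions: SmI2, methyl methacrylate, tBuOH, THF, −78 → 0 °C
Reagents that add atoms: methyl methacrylate, C=C(C)C(=O)OC
Why: Samarium diiodide-mediated ketyl–olefin coupling with lactonisation: the ketyl adds to the acrylate β-carbon (C18–C19), the resulting α-ester radical is reduced and protonated, and the samarium alkoxide closes the lactone (O34–C31) with loss of methoxide. The lower face of ring A carries the C1 methyl, C17, the C3 silyl ether and the C7 side chain, so the new C–C bond should form on the upper face (C19 axial, O34 equatorial). C20 is not controlled and is erased in step 9.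

Step 9
Reactants: 9 spiro α-methyl γ-lactone (ring C; both C20 epimers), 10 methyl (E)-but-2-enyl carbonate
Product: 12 C20-quaternary lactone bearing the but-3-en-2-yl group, via silyl ketene acetal 11 (not isolated)
Conditions: LiN(iPr)2, THF, −78 °C; Me3SiCl, −78 → 0 °C; then [Ir(cod)Cl]2 (2 mol%), (Ra,R,R)-binaphthol-derived N,N-bis(1-phenylethyl)phosphoramidite (4 mol%, preactivated with nPrNH2), 10, THF, 35 °C
Reagents that add atoms: none
Why: Iridium-catalysed branched-selective allylic substitution of an ester silyl ketene acetal; the methoxide released from the carbonate desilylates the acetal, and the enolate attacks the substituted terminus of the allyl–iridium complex (C20–C22). C22 is set by the phosphoramidite; C20 by the substrate, since the face of ring C flanked by the C2 hydrogen is more open than the one flanked by the C12 methylene. Ring C holds the only acidic α-hydrogen at this stage because ring B is still latent.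

Step 10
Reactants: 12 C20-quaternary lactone bearing the but-3-en-2-yl group
Product: 13 diol (C14 and C25 primary alcohols)
Conditions: 9-BBN, THF, 0 °C → rt; then H2O2, aq. NaOAc, 0 °C → rt
Reagents that add atoms: hydrogen peroxide, OO
Why: Anti-Markovnikov hydroboration of both terminal alkenes by a bulky dialkylborane, followed by oxidation with retention; the buffered oxidation spares the hindered spiro lactone and the silyl ethers.

Step 11
Reactants: 13 diol (C14 and C25 primary alcohols)
Product: 14 triol (C14, C17 and C25 primary alcohols)
Conditions: H2 (1 atm), Pd/C, EtOAc, rt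
Reagents that add atoms: none
Why: Hydrogenolysis of the benzyl ether; no alkene remains, and silyl ethers and the lactone are inert.

Step 12
Reactants: 14 triol (C14, C17 and C25 primary alcohols)
Product: 15 carboxylic acid holding rings A, B and C
Conditions: TEMPO (cat.), PhI(OAc)2, MeCN/H2O, rt
Reagents that add atoms: water, O
Why: Oxoammonium oxidation: the unhindered C14 and C25 alcohols should be oxidised first; the C14 aldehyde is trapped by the neopentyl C17 hydroxyl as a lactol and oxidised on to the ring B δ-lactone (C14–O16), while the C25 aldehyde is oxidised through its hydrate to the acid.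

Step 13
Reactants: 15 carboxylic acid holding rings A, B and C
Product: 16 acid chloride holding rings A, B and C
Conditions: 1-chloro-N,N,2-trimethylprop-1-en-1-amine, CH2Cl2, 0 °C → rt
Reagents that add atoms: 1-chloro-N,N,2-trimethylprop-1-en-1-amine, CC(C)=C(Cl)N(C)C
Why: Chlorination of the acid by an α-chloroenamine under neutral conditions; no hydrogen chloride is set free, so the tertiary silyl ether and the lactones should survive.

Step 14
Reactants: 17 methyl pyruvate
Product: 18 methyl 2-methyl-1,3-dioxolane-2-carboxylate
Conditions: ethylene glycol, TsOH (cat.), toluene, reflux, Dean–Stark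
Reagents that add atoms: ethylene glycol, OCCO
Why: Acid-catalysed ketalisation of the ketone with azeotropic removal of water.

Step 15
Reactants: 18 methyl 2-methyl-1,3-dioxolane-2-carboxylate
Product: 19 2-methyl-1,3-dioxolane-2-carbaldehyde
Conditions: iBu2AlH, CH2Cl2, −78 °C; aq. potassium sodium tartrate
Reagents that add atoms: none
Why: Partial reduction of an α-alkoxy ester; the chelated aluminium hemiacetal is stable at −78 °C and gives the aldehyde on work-up.

Step 16
Reactants: 16 acid chloride holding rings A, B and C, 19 2-methyl-1,3-dioxolane-2-carbaldehyde
Product: 21 cis β-lactone (C33 as in the target and C24 epimeric), via ketene 20 (not isolated)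
Conditions: iPr2NEt, O-trimethylsilylquinidine (15 mol%), LiClO4, CH2Cl2/Et2O, −78 → −40 °C, slow addition of 16
Reagents that add atoms: none
Why: iPr2NEt dehydrochlorinates 16 to the monosubstituted ketene 20, and the silylated alkaloid adds to its carbonyl carbon to give a (Z)-acylammonium enolate. This enolate adds to aldehyde 19, which is activated by lithium bound to the formyl and ketal oxygens, through a closed array that forms C24–C33; the lithium aldolate then attacks the acylammonium carbon in a 4-exo-trig closure that forms C25–O32 and releases the catalyst. The closest known reaction is the cinchona alkaloid and lithium perchlorate catalysed cyclocondensation of alkyl-substituted acid chlorides with aldehydes to cis-3,4-disubstituted β-lactones. C33 is set by the alkaloid, which shields one face of the enolate–aldehyde pair; C24 follows from the Z enolate and the closed transition state, hence the cis ring. The step needs chemoselective ketene formation and an aldehyde that cannot enolise: 16 carries the only acyl chloride, the amine does not remove the α-hydrogens of ring B, and 19 has no α-hydrogen. Slow addition of 16 keeps the ketene concentration low and suppresses its dimerisation; the resident C22 centre should be matched with, or overridden by, the catalyst.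

Step 17
Reactants: 21 cis β-lactone (C33 as in the target and C24 epimeric)
Product: 24 ring E lactone acetonide (C24 epimeric to the target), via keto lactone 22 (not isolated), via lactol 23 (not isolated)
Conditions: PPTS, acetone/H2O, reflux; concentrate; then 2-methoxypropene, PPTS (cat.), CH2Cl2, 0 °C
Reagents that add atoms: water, O; 2-methoxypropene, COC(C)=C
Why: Ketal exchange frees the C28 ketone, and a hydroxyl of its hydrate attacks the strained β-lactone carbonyl (5-exo-trig), expelling O32 and giving the ring E lactol with C24 and C33 unchanged. The cis-diol (O30–H, O32–H) is then tied as an acetonide, which locks the ring form of this pseudo-acid so that base cannot open it to the keto carboxylate.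

Step 18
Reactants: 24 ring E lactone acetonide (C24 epimeric to the target)
Product: 25 ring E lactone acetonide (C24 as in the target)
Conditions: LiN(iPr)2 (3 equiv), THF, −78 °C; then AcOH in THF, −78 °C
Reagents that add atoms: none
Why: Enolisation of the ring E lactone (the ring B lactone is enolised as well and returns unchanged) and kinetic protonation on the convex face of the cis-fused bicyclic enolate; the concave face is blocked by the dioxolane ring and its endo methyl. The proton therefore enters trans to O32 and C22 ends cis to O32, the contra-thermodynamic epimer that the cage needs. The low temperature should prevent β-elimination of the C33 oxygen.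

Step 19
Reactants: 25 ring E lactone acetonide (C24 as in the target)
Product: 26 bis-silyl ether of chermebilaene B (C3 OTBS and C7 OTES)
Conditions: CSA (cat.), toluene, 5 Å MS, 50 °C
Reagents that add atoms: none
Why: Acid-catalysed acetal exchange: the acetonide opens, O32 adds to the ring C lactone carbonyl C31 (closing the six-membered ring D) and O30 then closes ring F on C31, with loss of acetone, whose removal pulls the equilibrium. This is the intramolecular acid-catalysed formation of an orthoester from a carboxyl carbonyl and a proximal diol, as known for cage polyol esters. Only the C24 epimer 25 can span the cage, and closure fixes C28 and C31.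

Step 20
Reactants: 26 bis-silyl ether of chermebilaene B (C3 OTBS and C7 OTES)
Product: 27 chermebilaene B
Conditions: HF·pyridine, pyridine, THF, 0 °C → rt
Reagents that add atoms: none
Why: Fluoride-mediated cleavage of both silyl ethers under buffered conditions with little water, which should leave the caged orthoester, the acylated ketal and the lactones intact.

## Compound list

1 | (R)-carvone | CC(=C)[C@@H]1CC=C(C)C(=O)C1 | starting material
2 | (5R)-5-(2-hydroxypropan-2-yl)-2-methylcyclohex-2-en-1-one | CC1=CC[C@@H](C(C)(C)O)CC1=O | intermediate
3 | (5R)-2-methyl-5-[2-(triethylsilyloxy)propan-2-yl]cyclohex-2-en-1-one | CC1=CC[C@@H](C(C)(C)O[Si](CC)(CC)CC)CC1=O | intermediate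
4 | 6-[(benzyloxy)methyl]-2-methyl-5-[2-(triethylsilyloxy)propan-2-yl]cyclohex-2-en-1-one, 5,6-trans | CC1=CC[C@@H](C(C)(C)O[Si](CC)(CC)CC)[C@H](COCc2ccccc2)C1=O | intermediate
5 | 6-allyl-6-[(benzyloxy)methyl]-2-methyl-5-[2-(triethylsilyloxy)propan-2-yl]cyclohex-2-en-1-one, allyl trans and CH2OBn cis to the side chain | CC1=CC[C@@H](C(C)(C)O[Si](CC)(CC)CC)[C@](COCc2ccccc2)(CC=C)C1=O | intermediate
6 | cyclohex-2-en-1-ol from 5, hydroxyl cis to the side chain and to CH2OBn | CC1=CC[C@@H](C(C)(C)O[Si](CC)(CC)CC)[C@](COCc2ccccc2)(CC=C)[C@H]1O | intermediate
7 | 2,3-epoxy alcohol from 6, epoxide syn to the hydroxyl | C[C@]12O[C@H]1C[C@@H](C(C)(C)O[Si](CC)(CC)CC)[C@](COCc3ccccc3)(CC=C)[C@H]2O | intermediate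
8 | 2-allyl-2-[(benzyloxy)methyl]-5-(tert-butyldimethylsilyloxy)-6-methyl-3-[2-(triethylsilyloxy)propan-2-yl]cyclohexan-1-one; methyl, OTBS, side chain and CH2OBn all cis | C[C@H]1[C@@H](O[Si](C)(C)C(C)(C)C)C[C@@H](C(C)(C)O[Si](CC)(CC)CC)[C@](COCc2ccccc2)(CC=C)C1=O | intermediate
9 | spiro α-methyl γ-lactone (ring C on ring A; O34 cis to the C1 methyl; C20 epimers) | C[C@H]1[C@@H](O[Si](C)(C)C(C)(C)C)C[C@@H](C(C)(C)O[Si](CC)(CC)CC)[C@](COCc2ccccc2)(CC=C)[C@]12CC(C)C(=O)O2 | intermediate
10 | methyl (E)-but-2-enyl carbonate | C/C=C/COC(=O)OC | starting material
11 | trimethylsilyl ketene acetal of 9 | C[C@H]1[C@@H](O[Si](C)(C)C(C)(C)C)C[C@@H](C(C)(C)O[Si](CC)(CC)CC)[C@](COCc2ccccc2)(CC=C)[C@]12CC(C)=C(O[Si](C)(C)C)O2 | intermediate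
12 | C20-methyl C20-(but-3-en-2-yl) spiro lactone (C20 and C22 as in the target) | C[C@H]1[C@@H](O[Si](C)(C)C(C)(C)C)C[C@@H](C(C)(C)O[Si](CC)(CC)CC)[C@](COCc2ccccc2)(CC=C)[C@]12C[C@@](C)(C(=O)O2)[C@@H](C)C=C | intermediate
13 | diol from 12 (C14 and C25 primary alcohols, C17 benzyl ether) | C[C@H]1[C@@H](O[Si](C)(C)C(C)(C)C)C[C@@H](C(C)(C)O[Si](CC)(CC)CC)[C@](COCc2ccccc2)(CCCO)[C@]12C[C@@](C)(C(=O)O2)[C@@H](C)CCO | intermediate
14 | triol (C14, C17 and C25 primary alcohols) | C[C@H]1[C@@H](O[Si](C)(C)C(C)(C)C)C[C@@H](C(C)(C)O[Si](CC)(CC)CC)[C@](CO)(CCCO)[C@]12C[C@@](C)(C(=O)O2)[C@@H](C)CCO | intermediate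
15 | C25 carboxylic acid with rings A, B and C | C[C@H]1[C@@H](O[Si](C)(C)C(C)(C)C)C[C@@H](C(C)(C)O[Si](CC)(CC)CC)[C@]2(CCC(=O)OC2)[C@]12C[C@@](C)(C(=O)O2)[C@@H](C)CC(=O)O | intermediate
16 | C25 acid chloride with rings A, B and C | C[C@H]1[C@@H](O[Si](C)(C)C(C)(C)C)C[C@@H](C(C)(C)O[Si](CC)(CC)CC)[C@]2(CCC(=O)OC2)[C@]12C[C@@](C)(C(=O)O2)[C@@H](C)CC(=O)Cl | intermediate
17 | methyl pyruvate | CC(=O)C(=O)OC | starting material
18 | methyl 2-methyl-1,3-dioxolane-2-carboxylate | COC(=O)C1(C)OCCO1 | intermediate
19 | 2-methyl-1,3-dioxolane-2-carbaldehyde | O=CC1(C)OCCO1 | intermediate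
20 | ketene from 16 | C[C@H]1[C@@H](O[Si](C)(C)C(C)(C)C)C[C@@H](C(C)(C)O[Si](CC)(CC)CC)[C@]2(CCC(=O)OC2)[C@]12C[C@@](C)(C(=O)O2)[C@@H](C)C=C=O | intermediate
21 | cis β-lactone (C24–C33 and C25–O32 formed; C28 as dioxolane) | C[C@H]1[C@@H](O[Si](C)(C)C(C)(C)C)C[C@@H](C(C)(C)O[Si](CC)(CC)CC)[C@]2(CCC(=O)OC2)[C@]12C[C@@](C)(C(=O)O2)[C@@H](C)[C@@H]1C(=O)O[C@@H]1C1(C)OCCO1 | intermediate
22 | 4-acetyl cis β-lactone | C[C@H]1[C@@H](O[Si](C)(C)C(C)(C)C)C[C@@H](C(C)(C)O[Si](CC)(CC)CC)[C@]2(CCC(=O)OC2)[C@]12C[C@@](C)(C(=O)O2)[C@@H](C)[C@@H]1C(=O)O[C@@H]1C(C)=O | intermediate
23 | ring E lactol (C28 hemiketal, C33 hydroxyl, C22 trans to O32) | C[C@H]1[C@@H](O[Si](C)(C)C(C)(C)C)C[C@@H](C(C)(C)O[Si](CC)(CC)CC)[C@]2(CCC(=O)OC2)[C@]12C[C@@](C)(C(=O)O2)[C@@H](C)[C@@H]1C(=O)OC(C)(O)[C@H]1O | intermediate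
24 | ring E lactone with O30/O32 acetonide, C24 epimeric to the target | C[C@H]1[C@@H](O[Si](C)(C)C(C)(C)C)C[C@@H](C(C)(C)O[Si](CC)(CC)CC)[C@]2(CCC(=O)OC2)[C@]12C[C@@](C)(C(=O)O2)[C@@H](C)[C@@H]3C(=O)O[C@@]4(C)OC(C)(C)O[C@@H]34 | intermediate
25 | ring E lactone with O30/O32 acetonide, C24 as in the target | C[C@H]1[C@@H](O[Si](C)(C)C(C)(C)C)C[C@@H](C(C)(C)O[Si](CC)(CC)CC)[C@]2(CCC(=O)OC2)[C@]12C[C@@](C)(C(=O)O2)[C@@H](C)[C@H]3C(=O)O[C@@]4(C)OC(C)(C)O[C@@H]34 | intermediate
26 | chermebilaene B 3-O-TBS 10-O-TES bis-silyl ether | C[C@H]1[C@@H](O[Si](C)(C)C(C)(C)C)C[C@@H](C(C)(C)O[Si](CC)(CC)CC)[C@]2(CCC(=O)OC2)[C@]12C[C@]1(C)[C@@H](C)[C@H]3C(=O)O[C@@]4(C)O[C@@]1(O[C@@H]34)O2 | intermediate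
27 | chermebilaene B | C[C@H]1[C@@H](O)C[C@@H](C(C)(C)O)[C@]2(CCC(=O)OC2)[C@]12C[C@]1(C)[C@@H](C)[C@H]3C(=O)O[C@@]4(C)O[C@@]1(O[C@@H]34)O2 | target

## Step count and least certain steps

Total: 20 steps. Longest linear sequence: 18 steps from 1 (steps 1–13 and 16–20); aldehyde 19 takes 2 steps from 17.

Step 16 (key step). The bulky ammonium enolate may add only slowly to the hindered aldehyde, whose formyl carbon sits next to a fully substituted carbon, so that ketene dimerisation takes over. The preference of the catalyst may also clash with the resident C22 centre and erode the facial selectivity. Fallback, from 15 and returning at 21: the acid is converted through its pivaloyl mixed anhydride and lithiated (S)-4-benzyl-1,3-oxazolidin-2-one into the N-acyl oxazolidinone F1. Its boron enolate (Bu2BOTf, iPr2NEt) adds to 19 in an Evans aldol reaction to give the syn aldol F2, which has the same C24 and C33 configurations as 21. LiOH/H2O2 removes the auxiliary to give the β-hydroxy acid F3, and benzenesulfonyl chloride in pyridine closes the β-lactone through the activated carboxyl, with retention at C33, to give 21.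

Step 7. Instead of the hydride, the ring bond C18–C11 may migrate (ring contraction), or the allyl π bond or the benzyl ether oxygen may capture the developing C2 cation. The axial C2 methyl may also epimerise next to the new ketone. Fallback, from 7 and returning at 8: Dess–Martin periodinane oxidises the carbinol to the epoxy ketone F4. SmI2 in THF/MeOH at −78 °C cleaves the Cα–O bond to a samarium enolate, whose protonation from the face away from the axial C17 gives the β-hydroxy ketone F5. tBuMe2SiOTf with 2,6-lutidine then gives 8.

Step 9. The tetrasubstituted ketene acetal may attack the allyl–iridium complex sluggishly or at the unsubstituted terminus, and the facial bias at C20 may be small. Fallback, from 9 and returning at 12: Et3OBF4 and then NaOEt convert the lactone into the diethyl orthoester F6. Heating with (E)-but-2-en-1-ol and a trace of propanoic acid exchanges one ethoxy group and eliminates ethanol to the O-butenyl ketene acetal F7, whose [3,3] shift (Johnson–Claisen type) forms C20–C22 and gives 12. The C22 epimer is chosen through the alkene geometry of the butenol (E or Z) by way of the chair transition state, and C20 again through the face flanked by the C2 hydrogen.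

Step 18. The enolate may expel the C33 oxygen (β-elimination, which opens the acetonide), protonation may be unselective, or the strained product may revert on work-up. Fallback, from 15 through the imide F1 of the fallback to step 16, returning at 25: C24 is set when the C24–C33 bond is formed. A magnesium-catalysed anti-aldol reaction of F1 with 19 (MgCl2 (cat.), Et3N, Me3SiCl, EtOAc; acidic methanol work-up) gives the anti aldol F8 with C24 and C33 both as in the target. LiOH/H2O2 gives the anti β-hydroxy acid F9. The conditions of step 17 then remove the dioxolane, the acid closes onto the C28 hydrate to give the lactol F10, and this is trapped as acetonide 25.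

Step 19. The exchange may stall at the hydroxy lactol because too little is gained on closure. Acid and heat may also eliminate the C33 oxygen across C24–C33, or strip the tertiary silyl ether and dehydrate C7. Fallback, from 25 and returning at 27: an aprotic closure driven by silyl transfer replaces the protic one. Aqueous HF in MeCN removes the acetonide and both silyl ethers to give the tetraol lactol F11, and Me3SiCl with imidazole gives the tetrakis(trimethylsilyl) ether F12. Catalytic Me3SiOTf in CH2Cl2 at −78 °C then joins the two silyloxy groups on ring E to the ring C lactone carbonyl with loss of hexamethyldisiloxane. This is the lactone version of acetal formation from carbonyl compounds and bis-silylated diols, and it gives the caged bis(trimethylsilyl) ether F13. HF·pyridine then gives 27.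

## Further compounds

F1 | step 16 | N-acyl (S)-4-benzyl-1,3-oxazolidin-2-one of acid 15 | C[C@H]1[C@@H](O[Si](C)(C)C(C)(C)C)C[C@@H](C(C)(C)O[Si](CC)(CC)CC)[C@]2(CCC(=O)OC2)[C@]12C[C@@](C)(C(=O)O2)[C@@H](C)CC(=O)N1[C@@H](Cc2ccccc2)COC1=O
F2 | step 16 | syn aldol adduct of F1 and 19 | C[C@H]1[C@@H](O[Si](C)(C)C(C)(C)C)C[C@@H](C(C)(C)O[Si](CC)(CC)CC)[C@]2(CCC(=O)OC2)[C@]12C[C@@](C)(C(=O)O2)[C@@H](C)[C@@H]([C@H](O)C1(C)OCCO1)C(=O)N1[C@@H](Cc2ccccc2)COC1=O
F3 | step 16 | syn β-hydroxy acid | C[C@H]1[C@@H](O[Si](C)(C)C(C)(C)C)C[C@@H](C(C)(C)O[Si](CC)(CC)CC)[C@]2(CCC(=O)OC2)[C@]12C[C@@](C)(C(=O)O2)[C@@H](C)[C@@H]([C@H](O)C1(C)OCCO1)C(=O)O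
F4 | step 7 | α,β-epoxy ketone from 7 | C[C@]12O[C@H]1C[C@@H](C(C)(C)O[Si](CC)(CC)CC)[C@](COCc3ccccc3)(CC=C)C2=O
F5 | step 7 | β-hydroxy ketone (C3 hydroxyl and C1 methyl cis) | C[C@H]1[C@@H](O)C[C@@H](C(C)(C)O[Si](CC)(CC)CC)[C@](COCc2ccccc2)(CC=C)C1=O
F6 | step 9 | diethyl orthoester of lactone 9 | C[C@H]1[C@@H](O[Si](C)(C)C(C)(C)C)C[C@@H](C(C)(C)O[Si](CC)(CC)CC)[C@](COCc2ccccc2)(CC=C)[C@]12CC(C)C(OCC)(OCC)O2
F7 | step 9 | O-(E)-but-2-enyl ketene acetal of 9 | C[C@H]1[C@@H](O[Si](C)(C)C(C)(C)C)C[C@@H](C(C)(C)O[Si](CC)(CC)CC)[C@](COCc2ccccc2)(CC=C)[C@]12CC(C)=C(OC/C=C/C)O2
F8 | step 18 | anti aldol adduct of F1 and 19 (C24 and C33 as in the target) | C[C@H]1[C@@H](O[Si](C)(C)C(C)(C)C)C[C@@H](C(C)(C)O[Si](CC)(CC)CC)[C@]2(CCC(=O)OC2)[C@]12C[C@@](C)(C(=O)O2)[C@@H](C)[C@H]([C@H](O)C1(C)OCCO1)C(=O)N1[C@@H](Cc2ccccc2)COC1=O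
F9 | step 18 | anti β-hydroxy acid | C[C@H]1[C@@H](O[Si](C)(C)C(C)(C)C)C[C@@H](C(C)(C)O[Si](CC)(CC)CC)[C@]2(CCC(=O)OC2)[C@]12C[C@@](C)(C(=O)O2)[C@@H](C)[C@H]([C@H](O)C1(C)OCCO1)C(=O)O
F10 | step 18 | ring E lactol with C24 as in the target | C[C@H]1[C@@H](O[Si](C)(C)C(C)(C)C)C[C@@H](C(C)(C)O[Si](CC)(CC)CC)[C@]2(CCC(=O)OC2)[C@]12C[C@@](C)(C(=O)O2)[C@@H](C)[C@H]1C(=O)OC(C)(O)[C@H]1O
F11 | step 19 | desilylated ring E lactol (tetraol) | C[C@H]1[C@@H](O)C[C@@H](C(C)(C)O)[C@]2(CCC(=O)OC2)[C@]12C[C@@](C)(C(=O)O2)[C@@H](C)[C@H]1C(=O)OC(C)(O)[C@H]1O
F12 | step 19 | tetrakis(trimethylsilyl) ether of F11 | C[C@H]1[C@@H](O[Si](C)(C)C)C[C@@H](C(C)(C)O[Si](C)(C)C)[C@]2(CCC(=O)OC2)[C@]12C[C@@](C)(C(=O)O2)[C@@H](C)[C@H]1C(=O)OC(C)(O[Si](C)(C)C)[C@H]1O[Si](C)(C)C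
F13 | step 19 | chermebilaene B bis(trimethylsilyl) ether | C[C@H]1[C@@H](O[Si](C)(C)C)C[C@@H](C(C)(C)O[Si](C)(C)C)[C@]2(CCC(=O)OC2)[C@]12C[C@]1(C)[C@@H](C)[C@H]3C(=O)O[C@@]4(C)O[C@@]1(O[C@@H]34)O2
A1 | alternative 1 | trans-decalin hydroxy acetate with exocyclic C1=C2 alkene, C14 hydroxyl and C17 silyl ether | C=C1CC[C@H]2C(C)(C)[C@@H](O)CC[C@]2(CO[Si](C)(C)C(C)(C)C)[C@H]1COC(C)=O
A2 | alternative 2 | spiro-lactone enone with rings A and B and the free C7 carbinol | CC1=CC[C@@H](C(C)(C)O)[C@]2(CCC(=O)OC2)C1=O
A3 | alternative 3 | spiro γ-lactone with rings A, B and C, methyl ester on C19 and tert-butyl ester at C25 | C[C@H]1[C@@H](O[Si](C)(C)C(C)(C)C)C[C@@H](C(C)(C)O[Si](C)(C)C)[C@]2(CCC(=O)OC2)[C@]12[C@H](C(=O)OC)[C@@](C)(C(=O)O2)[C@@H](C)CC(=O)OC(C)(C)C
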